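**Plan**

- Numbering: the lactone (ring A) is O1, C2(=O), C3, C4, C5; C7 is the CH2 on C3 (towards the pyrone) and C8 the CH2 on C4 (towards the veratryl ring).
- Retrosynthesis: the 2-pyrone-6-carboxylic acid is traced back to a 3,4,5-trihydroxyphenyl ring (intradiol cleavage plus enol lactonisation in the forward sense), C5 to an acetal carbon, and then C3–C7 and C4–C8 are cut in one operation.
- Enabling feature: C3 and C4 are the α- and β-carbons of the C2 carbonyl and C8 is benzylic, so a 5-alkoxybutenolide can take a masked 3,4-dimethoxybenzoyl anion at C4 and its enolate a benzylic bromide at C3.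
- Forward: ring A is present from the start as a menthyl-acetal butenolide; C4–C8 and then C3–C7 form in one flask without ring closure; sulfur and the auxiliary are removed (ring A opens and recloses with C5 as CH2); the pyrone ring is made last from the deprotected pyrogallol.
- Stereochemistry: the (5R) acetal carbon, fixed by crystallisation of the l-menthyl acetal, directs the dithiane anti at C4; the dithiane directs the benzyl group anti at C3; this gives (3R,4R), after which the C5 stereocentre is erased.

Key step: step 7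

Remark: the target is read from its SMILES as the trans-(3R,4R) lactone; compounds 2 and 3 are racemic and 5 is a mixture of C5 epimers; the pyrone acid is assumed to arise from the 5-alkylpyrogallol by the peracid cleavage known for pyrogallol itself.

**Route**

Step 1
Reactants: 1 furfural
Product: 3 racemic 5-hydroxyfuran-2(5H)-one, via furfural 2,5-endoperoxide 2 (not isolated)
Conditions: O2, hν (visible), methylene blue (cat.), MeOH, 20 °C
Reagents that add atoms: dioxygen, O=O
Why: Dye-sensitised singlet-oxygen [4+2] cycloaddition to the furan gives endoperoxide 2, which methanol fragments with loss of the formyl carbon as methyl formate to the pseudo-acid 3 (Schenck-type photo-oxygenation of furfural), with no stereocentre to control.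

Step 2
Reactants: 3 racemic 5-hydroxyfuran-2(5H)-one; 4 (1R,2S,5R)-menthol
Product: 6 (5R)-5-[(1R,2S,5R)-menthyloxy]furan-2(5H)-one, via C5-epimeric menthyl acetal mixture 5 (not isolated)
Conditions: p-TsOH (cat.), toluene, reflux, Dean–Stark; crystallisation from petroleum ether, −20 °C; mother liquor re-equilibrated with p-TsOH and recrystallised
Reagents that add atoms: none
Why: Acid-catalysed acetalisation of the pseudo-acid with azeotropic water removal gives both C5 epimers, which interconvert under acid, and the (5R) diastereomer is the one expected to crystallise, so C5 is set by crystallisation-induced diastereomer enrichment under control of the menthyl group.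

Step 3
Reactants: 7 veratraldehyde (3,4-dimethoxybenzaldehyde)
Product: 8 2-(3,4-dimethoxyphenyl)-1,3-dithiane
Conditions: HS(CH2)3SH, BF3·OEt2 (cat.), CH2Cl2, 0 °C → rt
Reagents that add atoms: propane-1,3-dithiol, SCCCS
Why: Lewis-acid-catalysed dithioacetalisation of an aromatic aldehyde, to which the aryl methyl ethers are inert.

Step 4
Reactants: 9 methyl gallate (methyl 3,4,5-trihydroxybenzoate)
Product: 10 methyl 3,4,5-tris(benzyloxy)benzoate
Conditions: BnBr, K2CO3, DMF, 60 °C
Reagents that add atoms: benzyl bromide, BrCc1ccccc1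
Why: Williamson ether synthesis on the three phenols, the methyl ester being untouched by K2CO3 in DMF.

Step 5
Reactants: 10 methyl 3,4,5-tris(benzyloxy)benzoate
Product: 11 [3,4,5-tris(benzyloxy)phenyl]methanol
Conditions: LiAlH4, THF, 0 °C → rt; aqueous NaOH work-up
Reagents that add atoms: none
Why: Hydride reduction of the ester to the benzylic alcohol, aryl benzyl ethers being inert to LiAlH4.

Step 6
Reactants: 11 [3,4,5-tris(benzyloxy)phenyl]methanol
Product: 12 3,4,5-tris(benzyloxy)benzyl bromide
Conditions: PBr3 (0.4 equiv), CH2Cl2, 0 °C; used freshly prepared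
Reagents that add atoms: phosphorus tribromide, BrP(Br)Br
Why: Bromination of a benzylic alcohol through its phosphite ester (SN2 by bromide), with low temperature and sub-stoichiometric PBr3 protecting the benzyl ethers from HBr.

Step 7
Reactants: 8 2-(3,4-dimethoxyphenyl)-1,3-dithiane; 6 (5R)-5-[(1R,2S,5R)-menthyloxy]furan-2(5H)-one; 12 3,4,5-tris(benzyloxy)benzyl bromide
Product: 15 (3R,4R,5R)-4-[2-(3,4-dimethoxyphenyl)-1,3-dithian-2-yl]-5-[(1R,2S,5R)-menthyloxy]-3-[3,4,5-tris(benzyloxy)benzyl]dihydrofuran-2(3H)-one, via 2-lithio-2-(3,4-dimethoxyphenyl)-1,3-dithiane 13 (not isolated), via lithium enolate of the conjugate adduct 14 (not isolated)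
Conditions: n-BuLi, THF, −78 °C; then 6, −78 °C; then 12, DMPU, −78 °C → rt; aqueous NH4Cl
Reagents that add atoms: none
Why: n-BuLi removes the C2 proton of dithiane 8, the sulfur-stabilised carbanion 13 adds 1,4 to butenolide 6 to form C4–C8, and the resulting lithium enolate 14 is C-alkylated at C3 by the benzylic bromide 12 (SN2) to form C3–C7. The closest known reaction type is the tandem conjugate addition of lithiated aryl dithianes to butenolides and 5-alkoxybutenolides with in situ enolate benzylation, the standard entry to trans-dibenzylbutyrolactones. No ring is closed. C4 is set by attack on the butenolide face opposite the C5 menthyloxy group, and C3 by approach of the bromide to the enolate face opposite the bulky aryl-dithianyl group on C4, which should give the 3,4-trans-4,5-trans lactone with (3R,4R,5R) configuration. The step needs 1,4- over 1,2-addition, secured by the soft delocalised dithianyl anion and the unhindered β-carbon, and C-alkylation ahead of proton transfer, secured by the lithium enolate in THF/DMPU and the reactive benzylic bromide.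

Step 8
Reactants: 15 the dithianyl lactone of step 7
Product: 16 (3R,4R,5R)-4-(3,4-dimethoxybenzyl)-5-[(1R,2S,5R)-menthyloxy]-3-[3,4,5-tris(benzyloxy)benzyl]dihydrofuran-2(3H)-one
Conditions: NiCl2·6H2O, NaBH4, MeOH/THF, 0 °C → rt
Reagents that add atoms: none
Why: Nickel boride (Ni2B) generated in situ hydrogenolyses both benzylic C–S bonds (reductive desulfurisation) to leave the C8 methylene, while the aryl benzyl ethers, the acetal lactone and the untouched C3 and C4 stereocentres should survive at this temperature.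

Step 9
Reactants: 16 the menthyl acetal lactone of step 8
Product: 19 (3R,4R)-4-(3,4-dimethoxybenzyl)-3-[3,4,5-tris(benzyloxy)benzyl]dihydrofuran-2(3H)-one, via potassium formyl carboxylate 17 (not isolated), via potassium hydroxy carboxylate 18 (not isolated)
Conditions: NaBH4, KOH, EtOH/H2O, rt; then 2 M HCl to pH 1, rt
Reagents that add atoms: potassium hydroxide, [K+].[OH-] (its oxygen enters the carboxylate and can remain as the lactone carbonyl oxygen)
Why: Hydroxide opens the pseudo-ester to carboxylate 17 with loss of menthoxide, borohydride reduces the unmasked aldehyde to 18 faster than C4 can epimerise, and acidification closes the γ-lactone (saponification–reduction–lactonisation), so C5 becomes the ring CH2 while C3 and C4 keep their R,R configuration.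

Step 10
Reactants: 19 the tris(benzyloxy) lactone of step 9
Product: 20 (3R,4R)-4-(3,4-dimethoxybenzyl)-3-(3,4,5-trihydroxybenzyl)dihydrofuran-2(3H)-one
Conditions: H2 (1 atm), 10% Pd/C, EtOAc/MeOH, rt; filtered under argon and used at once
Reagents that add atoms: none
Why: Palladium-catalysed hydrogenolysis of the three aryl benzyl ethers, under which the lactone, the methyl ethers and the non-oxygenated benzylic C–C bonds are inert.

Step 11
Reactants: 20 the trihydroxybenzyl lactone of step 10
Product: 23 4-{[(3R,4R)-4-(3,4-dimethoxybenzyl)-2-oxotetrahydrofuran-3-yl]methyl}-2-oxo-2H-pyran-6-carboxylic acid, via hydroxy-ortho-quinone 21 (not isolated), via hydroxymuconic anhydride 22 (not isolated)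
Conditions: AcOOH (2.2 equiv, solution in AcOH), AcOH, 15 °C → rt
Reagents that add atoms: peracetic acid, CC(=O)OO
Why: Peracid intradiol cleavage of a pyrogallol, in which two-electron oxidation gives hydroxy-ortho-quinone 21, Baeyer–Villiger-type oxygen insertion between the two carbonyls gives anhydride 22 and acyl transfer to the neighbouring enol hydroxyl gives the 2-pyrone-6-carboxylic acid, the trihydroxy ring being far more electron-rich than the veratryl ring and no stereocentre being involved.

**Compound list**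

1 | furfural | O=Cc1ccco1 | starting material
2 | 2,3,7-trioxabicyclo[2.2.1]hept-5-ene-1-carbaldehyde (furfural 2,5-endoperoxide, racemic) | O=CC12OOC(O1)C=C2 | intermediate
3 | 5-hydroxyfuran-2(5H)-one (racemic) | OC1OC(=O)C=C1 | intermediate
4 | (1R,2S,5R)-menthol | CC(C)[C@@H]1CC[C@@H](C)C[C@H]1O | starting material
5 | 5-[(1R,2S,5R)-menthyloxy]furan-2(5H)-one, mixture of C5 epimers | CC(C)[C@@H]1CC[C@@H](C)C[C@H]1OC1OC(=O)C=C1 | intermediate
6 | (5R)-5-[(1R,2S,5R)-menthyloxy]furan-2(5H)-one | CC(C)[C@@H]1CC[C@@H](C)C[C@H]1O[C@@H]1OC(=O)C=C1 | intermediate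
7 | veratraldehyde | COc1ccc(C=O)cc1OC | starting material
8 | 2-(3,4-dimethoxyphenyl)-1,3-dithiane | COc1ccc(C2SCCCS2)cc1OC | intermediate
9 | methyl gallate | COC(=O)c1cc(O)c(O)c(O)c1 | starting material
10 | methyl 3,4,5-tris(benzyloxy)benzoate | COC(=O)c1cc(OCc2ccccc2)c(OCc2ccccc2)c(OCc2ccccc2)c1 | intermediate
11 | [3,4,5-tris(benzyloxy)phenyl]methanol | OCc1cc(OCc2ccccc2)c(OCc2ccccc2)c(OCc2ccccc2)c1 | intermediate
12 | 3,4,5-tris(benzyloxy)benzyl bromide | BrCc1cc(OCc2ccccc2)c(OCc2ccccc2)c(OCc2ccccc2)c1 | intermediate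
13 | 2-lithio-2-(3,4-dimethoxyphenyl)-1,3-dithiane | [Li]C1(c2ccc(OC)c(OC)c2)SCCCS1 | intermediate
14 | lithium (4R,5R)-4-[2-(3,4-dimethoxyphenyl)-1,3-dithian-2-yl]-5-[(1R,2S,5R)-menthyloxy]-4,5-dihydrofuran-2-olate | CC(C)[C@@H]1CC[C@@H](C)C[C@H]1O[C@@H]1OC(O[Li])=C[C@H]1C1(c2ccc(OC)c(OC)c2)SCCCS1 | intermediate
15 | (3R,4R,5R)-4-[2-(3,4-dimethoxyphenyl)-1,3-dithian-2-yl]-5-[(1R,2S,5R)-menthyloxy]-3-[3,4,5-tris(benzyloxy)benzyl]dihydrofuran-2(3H)-one | CC(C)[C@@H]1CC[C@@H](C)C[C@H]1O[C@@H]1OC(=O)[C@H](Cc2cc(OCc3ccccc3)c(OCc3ccccc3)c(OCc3ccccc3)c2)[C@H]1C1(c2ccc(OC)c(OC)c2)SCCCS1 | intermediate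
16 | (3R,4R,5R)-4-(3,4-dimethoxybenzyl)-5-[(1R,2S,5R)-menthyloxy]-3-[3,4,5-tris(benzyloxy)benzyl]dihydrofuran-2(3H)-one | CC(C)[C@@H]1CC[C@@H](C)C[C@H]1O[C@@H]1OC(=O)[C@H](Cc2cc(OCc3ccccc3)c(OCc3ccccc3)c(OCc3ccccc3)c2)[C@H]1Cc1ccc(OC)c(OC)c1 | intermediate
17 | potassium (2R,3R)-4-(3,4-dimethoxyphenyl)-3-formyl-2-[3,4,5-tris(benzyloxy)benzyl]butanoate | COc1ccc(C[C@@H](C=O)[C@@H](Cc2cc(OCc3ccccc3)c(OCc3ccccc3)c(OCc3ccccc3)c2)C(=O)[O-])cc1OC.[K+] | intermediate
18 | potassium (2R,3R)-4-(3,4-dimethoxyphenyl)-3-(hydroxymethyl)-2-[3,4,5-tris(benzyloxy)benzyl]butanoate | COc1ccc(C[C@@H](CO)[C@@H](Cc2cc(OCc3ccccc3)c(OCc3ccccc3)c(OCc3ccccc3)c2)C(=O)[O-])cc1OC.[K+] | intermediate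
19 | (3R,4R)-4-(3,4-dimethoxybenzyl)-3-[3,4,5-tris(benzyloxy)benzyl]dihydrofuran-2(3H)-one | COc1ccc(C[C@H]2COC(=O)[C@@H]2Cc2cc(OCc3ccccc3)c(OCc3ccccc3)c(OCc3ccccc3)c2)cc1OC | intermediate
20 | (3R,4R)-4-(3,4-dimethoxybenzyl)-3-(3,4,5-trihydroxybenzyl)dihydrofuran-2(3H)-one | COc1ccc(C[C@H]2COC(=O)[C@@H]2Cc2cc(O)c(O)c(O)c2)cc1OC | intermediate
21 | (3R,4R)-4-(3,4-dimethoxybenzyl)-3-[(5-hydroxy-3,4-dioxocyclohexa-1,5-dien-1-yl)methyl]dihydrofuran-2(3H)-one | COc1ccc(C[C@H]2COC(=O)[C@@H]2CC2=CC(=O)C(=O)C(O)=C2)cc1OC | intermediate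
22 | (3R,4R)-4-(3,4-dimethoxybenzyl)-3-[(3-hydroxy-2,7-dioxo-2,7-dihydrooxepin-5-yl)methyl]dihydrofuran-2(3H)-one | COc1ccc(C[C@H]2COC(=O)[C@@H]2CC2=CC(=O)OC(=O)C(O)=C2)cc1OC | intermediate
23 | 4-{[(3R,4R)-4-(3,4-dimethoxybenzyl)-2-oxotetrahydrofuran-3-yl]methyl}-2-oxo-2H-pyran-6-carboxylic acid | COc1ccc(C[C@H]2COC(=O)[C@@H]2Cc2cc(C(=O)O)oc(=O)c2)cc1OC | target

**Step count**

Total: 11 steps. Longest linear sequence: 8 steps (9 → 10 → 11 → 12 → 15 → 16 → 19 → 20 → 23, steps 4 to 11).

**Steps most likely to fail**

Step 11. The transient hydroxy-ortho-quinone may couple oxidatively with triphenol that has not yet reacted, and excess peracid may begin to oxidise the veratryl ring. The fallback sets out from 20 and returns at 23 by separating dehydrogenation from oxygen insertion. Triphenol 20 would be added slowly to o-chloranil in Et2O/THF at −40 °C, so that free pyrogallol never accumulates, to give quinone 21 in solution. One equivalent of 3-chloroperbenzoic acid in CH2Cl2 at −20 °C (Baeyer–Villiger ring expansion of an ortho-quinone to a muconic anhydride) would then give 22, and aqueous acetic acid would complete the acyl transfer to 23. This fallback makes no compound outside the list (F0).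

Step 7. C-alkylation of the hindered lithium enolate next to the quaternary dithiane carbon may be slow, so that proton transfer leaves only the conjugate adduct. The fallback sets out from 6 and 8 and returns at 15 by decoupling the two bond formations. The addition of 13 (from 8 and n-BuLi) to 6 would be quenched at −78 °C with acetic acid and the trans adduct (4R,5R)-4-[2-(3,4-dimethoxyphenyl)-1,3-dithian-2-yl]-5-[(1R,2S,5R)-menthyloxy]dihydrofuran-2(3H)-one F1 isolated. Its enolate, regenerated with LiN(SiMe3)2 in THF/DMPU at −78 °C, would then be benzylated with 12 anti to the dithiane to give 15.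

Step 9. C4 may epimerise through enolisation of the transient aldehyde in the alkaline medium, or the hindered acetal may open incompletely. The fallback sets out from 16 and returns at 19 by removing the auxiliary under acid first. Hydrolysis of 16 with 2 M HCl in dioxane at 60 °C would give the pseudo-acid (3R,4R)-4-(3,4-dimethoxybenzyl)-5-hydroxy-3-[3,4,5-tris(benzyloxy)benzyl]dihydrofuran-2(3H)-one F2 as a mixture of C5 anomers. Reduction of F2 with NaBH4 in THF/aqueous NaHCO3 at 0 °C (pseudo-acid to lactone reduction) followed by acidification would return 19.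

**Further compounds**

F0 | step 11 | none | none
F1 | step 7 | (4R,5R)-4-[2-(3,4-dimethoxyphenyl)-1,3-dithian-2-yl]-5-[(1R,2S,5R)-menthyloxy]dihydrofuran-2(3H)-one | CC(C)[C@@H]1CC[C@@H](C)C[C@H]1O[C@@H]1OC(=O)C[C@H]1C1(c2ccc(OC)c(OC)c2)SCCCS1
F2 | step 9 | (3R,4R)-4-(3,4-dimethoxybenzyl)-5-hydroxy-3-[3,4,5-tris(benzyloxy)benzyl]dihydrofuran-2(3H)-one, mixture of C5 anomers | OC1OC(=O)[C@H](Cc2cc(OCc3ccccc3)c(OCc3ccccc3)c(OCc3ccccc3)c2)[C@H]1Cc1ccc(OC)c(OC)c1
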